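**Retrosynthetic overview**
- Target ⇐ aromatic Claisen rearrangement of the 4-O-(1,1-dimethylallyl) ether; this ether both blocks the para phenol and is the latent C5 prenyl group.
- ⇐ Key operation: one flask closes two rings in sequence, the oxirane (Shi epoxidation) and then the dihydrofuran (5-exo phenoxide opening); catalyst control plus inversion sets the (S) centre.
- ⇐ Pd-catalysed O-tert-prenylation of the para OH ⇐ mono-C-prenylation ⇐ Hoesch acylation of phloroglucinol with 3-(4-methoxyphenyl)propanenitrile.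
- Ring order: both benzene rings are bought; the oxirane (transient) and the dihydrofuran form together in step 5; no ring is made after that.

Assumption: the stereocentre in the given SMILES is read as (S); reagents named only on Conditions lines (n-BuLi, ClCO2Me, the D-fructose-derived Shi ketone, 2KHSO5·KHSO4·K2SO4) are bought.

**Route**

Step 1
Reactants: 1 phloroglucinol; 2 3-(4-methoxyphenyl)propanenitrile
Product: 4 3-(4-methoxyphenyl)-1-(2,4,6-trihydroxyphenyl)propan-1-one, via ketiminium chloride 3 (not isolated)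
Conditions: HCl (g), ZnCl2 (0.3 equiv), Et2O, 0 °C, 24 h; then H2O, reflux, 2 h
Reagents that add atoms: water O
Why: Houben–Hoesch acylation, in which the HCl/ZnCl2-activated nitrile attacks the very electron-rich phloroglucinol ring once (the ketiminium salt deactivates it and the anisole ring is too poor a nucleophile) and hydrolysis of the salt gives the aryl ketone.

Step 2
Reactants: 4 3-(4-methoxyphenyl)-1-(2,4,6-trihydroxyphenyl)propan-1-one; 5 1-bromo-3-methylbut-2-ene (prenyl bromide, 1.0 equiv)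
Product: 6 3-(4-methoxyphenyl)-1-[2,4,6-trihydroxy-3-(3-methylbut-2-en-1-yl)phenyl]propan-1-one
Conditions: 10% aq. KOH, 0 °C to rt, 3 h
Reagents that add atoms: none
Why: C-alkylation of the ambident phloroglucinolate by an allylic bromide (favoured over O-alkylation in water), where C3′ and C5′ are equivalent so only one mono-prenyl isomer exists and one equivalent of 5 limits diprenylation.

Step 3
Reactants: 7 2-methylbut-3-en-2-ol
Product: 9 methyl 2-methylbut-3-en-2-yl carbonate, via lithium alkoxide 8 (not isolated)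
Conditions: n-BuLi, THF, −78 °C; then ClCO2Me, −78 °C to rt
Reagents that add atoms: methyl chloroformate COC(=O)Cl
Why: Alkoxycarbonylation of a preformed tertiary lithium alkoxide (carbonate formation), which avoids the sluggish direct acylation of the hindered allylic alcohol.

Step 4
Reactants: 6 3-(4-methoxyphenyl)-1-[2,4,6-trihydroxy-3-(3-methylbut-2-en-1-yl)phenyl]propan-1-one; 9 methyl 2-methylbut-3-en-2-yl carbonate (1.2 equiv)
Product: 10 1-{2,6-dihydroxy-3-(3-methylbut-2-en-1-yl)-4-[(2-methylbut-3-en-2-yl)oxy]phenyl}-3-(4-methoxyphenyl)propan-1-one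
Conditions: Pd(PPh3)4 (3 mol%), THF, 0 °C, 2 h
Reagents that add atoms: none
Why: Tsuji–Trost O-allylation, in which zerovalent palladium ionises 9 to a 1,1-dimethyl-π-allyl complex plus methoxide that deprotonates the most acidic, non-chelated para phenol, and the phenoxide attacks the more substituted allyl terminus at low temperature to give the tertiary (reverse-prenyl) ether.

Step 5
Reactants: 10 1-{2,6-dihydroxy-3-(3-methylbut-2-en-1-yl)-4-[(2-methylbut-3-en-2-yl)oxy]phenyl}-3-(4-methoxyphenyl)propan-1-one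
Product: 12 1-{(2S)-6-hydroxy-2-(2-hydroxypropan-2-yl)-4-[(2-methylbut-3-en-2-yl)oxy]-2,3-dihydro-1-benzofuran-7-yl}-3-(4-methoxyphenyl)propan-1-one, via epoxide 11 (not isolated)
Conditions: Shi ketone (from D-fructose, 30 mol%), 2KHSO5·KHSO4·K2SO4, K2CO3, Bu4NHSO4, MeCN/CH2(OMe)2/aq. Na2B4O7 buffer (pH 10.5), 0 °C, 3 h; then rt, 12 h
Reagents that add atoms: potassium peroxymonosulfate KHSO5 [K+].[O-]S(=O)(=O)OO
Why: Shi asymmetric epoxidation followed in the same flask by 5-exo-tet epoxide opening, in which the chiral dioxirane oxidises only the electron-rich trisubstituted alkene (the monosubstituted vinyl group is far slower) through the spiro transition state to the (R)-epoxide, and at pH 10.5 the 2′-phenoxide (the only free oxygen next to it, since O4′ is etherified) attacks the secondary epoxide carbon with inversion to give the (S)-dihydrofuran and the tertiary alcohol, so that oxirane and dihydrofuran are both closed in one operation.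

Step 6
Reactants: 12 1-{(2S)-6-hydroxy-2-(2-hydroxypropan-2-yl)-4-[(2-methylbut-3-en-2-yl)oxy]-2,3-dihydro-1-benzofuran-7-yl}-3-(4-methoxyphenyl)propan-1-one
Product: 14 1-[(2S)-4,6-dihydroxy-2-(2-hydroxypropan-2-yl)-5-(3-methylbut-2-en-1-yl)-2,3-dihydro-1-benzofuran-7-yl]-3-(4-methoxyphenyl)propan-1-one, via dienone 13 (not isolated)
Conditions: PhNEt2, 130 °C, 3 h, Ar
Reagents that add atoms: none
Why: Aromatic Claisen rearrangement ([3,3]-sigmatropic shift) of the 1,1-dimethylallyl ether to C5, the only free ortho carbon, followed by enolisation of the dienone, turns the ether into the C-prenyl group and frees the 4-OH, while the remote ether stereocentre is untouched.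

**Compound list**
1 | phloroglucinol (benzene-1,3,5-triol) | Oc1cc(O)cc(O)c1 | starting material
2 | 3-(4-methoxyphenyl)propanenitrile | COc1ccc(CCC#N)cc1 | starting material
3 | 3-(4-methoxyphenyl)-1-(2,4,6-trihydroxyphenyl)propan-1-iminium chloride | COc1ccc(CCC(=[NH2+])c2c(O)cc(O)cc2O)cc1.[Cl-] | intermediate
4 | 3-(4-methoxyphenyl)-1-(2,4,6-trihydroxyphenyl)propan-1-one | COc1ccc(CCC(=O)c2c(O)cc(O)cc2O)cc1 | intermediate
5 | 1-bromo-3-methylbut-2-ene (prenyl bromide) | CC(C)=CCBr | starting material
6 | 3-(4-methoxyphenyl)-1-[2,4,6-trihydroxy-3-(3-methylbut-2-en-1-yl)phenyl]propan-1-one | COc1ccc(CCC(=O)c2c(O)cc(O)c(CC=C(C)C)c2O)cc1 | intermediate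
7 | 2-methylbut-3-en-2-ol | CC(C)(O)C=C | starting material
8 | lithium 2-methylbut-3-en-2-olate | [Li+].CC(C)([O-])C=C | intermediate
9 | methyl 2-methylbut-3-en-2-yl carbonate | COC(=O)OC(C)(C)C=C | intermediate
10 | 1-{2,6-dihydroxy-3-(3-methylbut-2-en-1-yl)-4-[(2-methylbut-3-en-2-yl)oxy]phenyl}-3-(4-methoxyphenyl)propan-1-one | COc1ccc(CCC(=O)c2c(O)cc(OC(C)(C)C=C)c(CC=C(C)C)c2O)cc1 | intermediate
11 | 1-{3-{[(2R)-3,3-dimethyloxiran-2-yl]methyl}-2,6-dihydroxy-4-[(2-methylbut-3-en-2-yl)oxy]phenyl}-3-(4-methoxyphenyl)propan-1-one | COc1ccc(CCC(=O)c2c(O)cc(OC(C)(C)C=C)c(C[C@H]3OC3(C)C)c2O)cc1 | intermediate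
12 | 1-{(2S)-6-hydroxy-2-(2-hydroxypropan-2-yl)-4-[(2-methylbut-3-en-2-yl)oxy]-2,3-dihydro-1-benzofuran-7-yl}-3-(4-methoxyphenyl)propan-1-one | COc1ccc(CCC(=O)c2c(O)cc(OC(C)(C)C=C)c3c2O[C@H](C(C)(C)O)C3)cc1 | intermediate
13 | (2S)-6-hydroxy-2-(2-hydroxypropan-2-yl)-7-[3-(4-methoxyphenyl)propanoyl]-5-(3-methylbut-2-en-1-yl)-2,3-dihydro-1-benzofuran-4(5H)-one (both C5 epimers) | COc1ccc(CCC(=O)C2=C(O)C(CC=C(C)C)C(=O)C3=C2O[C@H](C(C)(C)O)C3)cc1 | intermediate
14 | 1-[(2S)-4,6-dihydroxy-2-(2-hydroxypropan-2-yl)-5-(3-methylbut-2-en-1-yl)-2,3-dihydro-1-benzofuran-7-yl]-3-(4-methoxyphenyl)propan-1-one (CNP0150199.1) | COc1ccc(CCC(=O)c2c(O)c(CC=C(C)C)c(O)c3c2O[C@H](C(C)(C)O)C3)cc1 | target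

**Step count**
Total steps: 6. Longest linear sequence: 5 (steps 1, 2, 4, 5, 6); step 3 is a one-step side branch.

**Three steps most likely to fail, each with a fallback**

Risk 1, step 5. The dioxirane may oxidise the free phenoxide ring instead of the alkene, or the epoxide may open without control. The fallback sets out from 10. Both free phenols are acetylated (Ac2O, Et3N, DMAP, CH2Cl2) to give the diacetate F4. Shi epoxidation of F4 under the step 5 conditions then gives the isolable (R)-epoxide diacetate F5. K2CO3 in MeOH at rt removes both acetates, and the 2′-phenoxide closes the dihydrofuran with inversion, passing through 11. This comes back to the route at 12.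

Risk 2, step 4. The π-allyl complex may alkylate carbon (C5′), give the linear ether, or react at an ortho phenol. The fallback sets out from 6. The para phenol is etherified with 3-chloro-3-methylbut-1-yne (K2CO3, KI, CuI, acetone, reflux) to give the 1,1-dimethylpropargyl ether F3. Semihydrogenation of the alkyne (H2, Pd/CaCO3 poisoned with Pb(OAc)2, quinoline, EtOAc) leaves the prenyl alkene alone. This comes back to the route at 10.

Risk 3, step 2. Direct C-prenylation gives mono-, di- and O-prenyl mixtures in moderate yield. The fallback sets out from 4. Its para phenol is O-alkylated with carbonate 9 and Pd(PPh3)4 (THF, 0 °C) to give the para 1,1-dimethylallyl ether F1. Heating in PhNEt2 at 120 °C brings about an aromatic Claisen rearrangement through the ortho-dienone F2, which installs exactly one C-prenyl group (both ortho carbons are equivalent). This comes back to the route at 6.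

**Further compounds**
F1 | step 2 | 1-{2,6-dihydroxy-4-[(2-methylbut-3-en-2-yl)oxy]phenyl}-3-(4-methoxyphenyl)propan-1-one | COc1ccc(CCC(=O)c2c(O)cc(OC(C)(C)C=C)cc2O)cc1
F2 | step 2 | 3,5-dihydroxy-4-[3-(4-methoxyphenyl)propanoyl]-6-(3-methylbut-2-en-1-yl)cyclohexa-2,4-dien-1-one | COc1ccc(CCC(=O)C2=C(O)C(CC=C(C)C)C(=O)C=C2O)cc1
F3 | step 4 | 1-{2,6-dihydroxy-3-(3-methylbut-2-en-1-yl)-4-[(2-methylbut-3-yn-2-yl)oxy]phenyl}-3-(4-methoxyphenyl)propan-1-one | COc1ccc(CCC(=O)c2c(O)cc(OC(C)(C)C#C)c(CC=C(C)C)c2O)cc1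
F4 | step 5 | 2-[3-(4-methoxyphenyl)propanoyl]-4-(3-methylbut-2-en-1-yl)-5-[(2-methylbut-3-en-2-yl)oxy]-1,3-phenylene diacetate | COc1ccc(CCC(=O)c2c(OC(C)=O)cc(OC(C)(C)C=C)c(CC=C(C)C)c2OC(C)=O)cc1
F5 | step 5 | 4-{[(2R)-3,3-dimethyloxiran-2-yl]methyl}-2-[3-(4-methoxyphenyl)propanoyl]-5-[(2-methylbut-3-en-2-yl)oxy]-1,3-phenylene diacetate | COc1ccc(CCC(=O)c2c(OC(C)=O)cc(OC(C)(C)C=C)c(C[C@H]3OC3(C)C)c2OC(C)=O)cc1
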